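**The charge.** Book every mole of substrate before you rank these flasks.

the same everywhere: left-handed substrate 0.20 M; right-handed substrate 0.20 M
- west: partner 0.43 M; run made earlier
- south: partner 2.3 M; run made earlier
- eta: partner 0.600 M; time 6.0 min
- zeta: partner 1.20 M; time 6.0 min
- gamma: partner 0.300 M; time 6.0 min
- alpha: partner 2.00 M; time 6.0 min
- epsilon: partner 0.440 M; time 6.0 min

| run | time / min | left-handed product / % | right-handed product / % |
|---|---|---|---|
| west | 0.500 | 53.1 | 19.2 |
| west | 1.00 | 54.6 | 18.2 |
| west | 1.50 | 55.6 | 21.6 |
| west | 2.00 | 58.9 | 22.5 |
| west | 2.50 | 59.6 | 22.7 |
| west | 3.00 | 59.5 | 20.5 |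
| south | 0.500 | 51.5 | 40.1 |
| south | 1.00 | 50.8 | 42.4 |
| south | 1.50 | 52.9 | 42.9 |
| south | 2.00 | 52.9 | 42.1 |
| south | 2.50 | 52.0 | 43.7 |
| south | 3.00 | 53.5 | 42.6 |

(scatter of a reading: 1 percentage point)

- partner is single-handed; left-handed substrate and right-handed substrate are mirror images of each other, charged as a racemate, each of them at the stated concentration
- the handed part of partner does not stay in what it makes, so the products of the two hands are mirror images too

- ranking by excess of left-handed product over right-handed product, from high to low, at 6.0 min (eta / zeta / gamma / alpha / epsilon)
- the excess of left-handed product over right-handed product of the flask you put first, at 6.0 min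
- the excess of left-handed product over right-handed product of the flask you put last, at 6.0 min

**West ledger.** I averaged the last 3 readings of each run. West held 59.3% of the charge as left-handed product and 21.9% as right-handed product, so 18.8% stood in neither column. South held 52.8% and 42.8%. Left-handed product beyond its own half of the charge must have come across from the right-handed side. Of what right-handed product did not take, that crossing was 33.2% in west and 38.9% in south.

**Capture number.** I took left-handed substrate as served first, since west already showed 53.1% of left-handed product at 0.500 min, more than its 19.2% of right-handed product, and reckoned with the partner it leaves free, c(partner) − c(left-handed substrate). The capture number is right-handed product divided by the rest of the right-handed side, per molar of that free partner. It read 3.39 M⁻¹ in west and 2.83 M⁻¹ in south.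

**Gamma's books.** In gamma, partner at 0.300 M is the limiting reagent, under the 0.400 M of substrate. By the west numbers, I put gamma's right-handed product at 12.7% of the charge and its left-handed product at 62.4%. In my books, left-handed substrate took 0.20 M of the partner, right-handed product 0.0508 M, and the crossing 0.0496 M. That closed at 0.300 M. The excess, (left − right)/(left + right), was 66.3%. For alpha, with 41.8% as right-handed product, the south numbers gave 12.0%.

**The forecast.** It ranked gamma > epsilon > eta > zeta > alpha, with 55% first and 12% last, calling gamma “limited by partner supply, so it is less certain”. My order, by rising free partner, was the same, and my alpha figure was close. My gamma stood higher than the forecast's.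

**The result.** The simulation gave gamma > epsilon > eta > zeta > alpha, with 60.6% for gamma and 12.3% for alpha. That gamma figure stood under mine. It stood above the forecast's.

    partner + left-handed substrate → left-handed product (k = 1.45 M⁻¹ s⁻¹)
    partner + right-handed substrate → right-handed product (k = 0.137 M⁻¹ s⁻¹)
    left-handed substrate ⇌ achiral form (K = 0.371, k = 0.0300 s⁻¹)
    right-handed substrate ⇌ achiral form (K = 0.371, k = 0.0300 s⁻¹)
    achiral form → side product (k = 0.0825 s⁻¹)
    2 partner → self-condensation product (k = 0.0536 M⁻¹ s⁻¹)

**Come to rest.** Read back, gamma's 13.3% of right-handed product gave a capture number of 3.62 M⁻¹ against 3.39 M⁻¹. On zeta, 3.39 M⁻¹ gave 38.6% of right-handed product, and the simulation gave 37.7%. At 6.00 min gamma still held 0.70% of its left-handed substrate and 0.72% of its right-handed substrate. By 60.0 min gamma's side product had moved from 31.8% to 32.6%, while its left-handed and right-handed products stood at 54.1% and 13.3%. The excess then read 60.6% for gamma and 12.3% for alpha.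

(All runs were generated by integration with constants of no real substance, noise included.)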